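**Retrosynthetic overview**
- Target 18 is cut at the methylene bridge into pyrone 15, chromene ketone 11 and a one-carbon unit (Mannich / methylidene-pyrandione coupling, last step).
- Chromene 11 comes from acylphloroglucinol 8 and 3-methylbut-2-enal (condensation / oxa-6π ring closure).
- Ketone 8 comes from phloroglucinol and (S)-2-methylbutanoic acid 5 (Friedel–Crafts acylation).
- Acid 5 comes from the achiral bis-silyl ketene acetal 3 (from tiglic acid) by a catalytic enantioselective protonation with a chiral Brønsted acid, which sets the only stereocentre.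
- Ring order: the benzene ring is bought; the pyranone ring is made in a side branch (step 5); the 2H-pyran ring of the chromene is closed in step 4, before the bridge.

Assumption: both antipodes of the chiral acid catalyst are at hand, and the one that gives the dextrorotatory (S)-acid 5 is fixed in a first run.

**Step 1**
Reactants: 1 tiglic acid ((E)-2-methylbut-2-enoic acid)
Product: 3 1,1-bis(triethylsilyloxy)-2-methylbut-1-ene, via triethylsilyl tiglate 2 (not isolated)
Conditions: Et3SiCl, Et3N, hexane, 0 °C to rt, filter under Ar; then Et3SiH, RhCl(PPh3)3 (0.5 mol %), 70 °C; vacuum distillation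
Reagents that add atoms: chlorotriethylsilane, CC[Si](Cl)(CC)CC; triethylsilane, CC[SiH](CC)CC
Why: O-silylation followed by rhodium-catalysed 1,4-hydrosilylation (conjugate hydrosilylation) of the enoate puts hydride on C3 and silicon on the carbonyl oxygen, and because both oxygen substituents are the same Et3SiO group the ketene acetal 3 is one achiral compound with no E/Z isomers.

**Step 2**
Reactants: 3 1,1-bis(triethylsilyloxy)-2-methylbut-1-ene
Product: 5 (S)-2-methylbutanoic acid, via triethylsilyl (S)-2-methylbutanoate 4 (not isolated)
Conditions: confined BINOL-derived imidodiphosphorimidate (IDPi, N-triflyl core, bulky 3,3'-aryl walls; 2 mol %), MeOH (1.05 equiv, slow addition), methylcyclohexane/toluene, −78 °C; then aq. NaHCO3, acidify, extract, distil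
Reagents that add atoms: none
Why: Proposed new method: the chiral acid protonates C2 of the electron-rich ketene acetal inside its confined anion pocket, the resulting bis-siloxycarbenium/anion pair collapses to silyl ester 4 and silylated catalyst, and methanol turns the catalyst over (as Et3SiOMe); since C1 carries two identical Et3SiO groups the two faces differ only by methyl versus ethyl, a discrimination that confined IDPi pockets already achieve in additions to 2-butanone, while slow methanol addition at −78 °C in a non-polar solvent keeps uncatalysed methanolysis negligible; the closest known reaction type is the chiral disulfonimide-catalysed protonation of bis-silyl ketene acetals of 2-arylpropionic acids with methanol, not yet shown for a purely aliphatic methyl/ethyl acetal; this sets the (S) centre.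

**Step 3**
Reactants: 5 (S)-2-methylbutanoic acid; 6 phloroglucinol (benzene-1,3,5-triol)
Product: 8 (2S)-2-methyl-1-(2,4,6-trihydroxyphenyl)butan-1-one, via (S)-2-methylbutanoyl chloride 7 (not isolated)
Conditions: (COCl)2, DMF (cat.), CH2Cl2, 0 °C to rt; then added to 6, AlCl3 (4 equiv), CH2Cl2/PhNO2, 0 °C to rt; ice/HCl
Reagents that add atoms: oxalyl chloride, O=C(Cl)C(=O)Cl (its chlorine is carried by 7 only and is lost again in 8)
Why: Friedel–Crafts acylation of the threefold-symmetric, highly activated arene gives a single mono-ketone (the product is a deactivated vinylogous acid), and base-free acid chloride formation with acylation at or below room temperature leaves the untouched alpha centre unenolised.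

**Step 4**
Reactants: 8 (2S)-2-methyl-1-(2,4,6-trihydroxyphenyl)butan-1-one; 9 3-methylbut-2-enal
Product: 11 (2S)-1-(5,7-dihydroxy-2,2-dimethyl-2H-chromen-8-yl)-2-methylbutan-1-one, via ortho-quinone methide dienone 10 (not isolated)
Conditions: 9 (0.9 equiv), ethylenediammonium diacetate (10 mol %), toluene, 100 °C; chromatography
Reagents that add atoms: none
Why: Amine-salt-catalysed Knoevenagel-type condensation at a free ring carbon gives dienone 10, whose oxa-6π electrocyclisation onto the oxygen next to the acyl group closes the 2H-pyran ring of 11; closure onto the para oxygen gives the 6-acyl isomer, expected in comparable amount and removed by chromatography, and the remote stereocentre is not affected by the weakly acidic/basic medium.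

**Step 5**
Reactants: 12 pentan-3-one; 13 malonyl dichloride
Product: 15 6-ethyl-4-hydroxy-5-methyl-2H-pyran-2-one, via 3-(trimethylsilyloxy)pent-2-ene 14 (not isolated)
Conditions: Me3SiOTf, Et3N, Et2O, 0 °C, ether layer decanted from the ammonium triflate; then 13, Et2O, −78 °C to rt; filter the precipitated pyrone
Reagents that add atoms: trimethylsilyl triflate, C[Si](C)(C)OS(=O)(=O)C(F)(F)F (its silyl group is carried by 14 only)
Why: C-acylation of the silyl enol ether by one acid chloride (loss of Me3SiCl) and ring closure of the enol oxygen onto the second (loss of HCl) give the 4-hydroxy-2-pyranone directly (silyl enol ether / malonyl dichloride pyranone synthesis).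

**Step 6**
Reactants: 15 6-ethyl-4-hydroxy-5-methyl-2H-pyran-2-one; 11 (2S)-1-(5,7-dihydroxy-2,2-dimethyl-2H-chromen-8-yl)-2-methylbutan-1-one
Product: 18 3-({5,7-dihydroxy-2,2-dimethyl-8-[(2S)-2-methylbutanoyl]-2H-chromen-6-yl}methyl)-6-ethyl-4-hydroxy-5-methyl-2H-pyran-2-one, via pyrone Mannich base 16 (not isolated), via 3-methylidene pyrandione 17 (not isolated)
Conditions: 15, CH2=NMe2+ I− (1.0 equiv), CHCl3, rt, 1 h; then 11 (1.0 equiv), 50 °C
Reagents that add atoms: N,N-dimethylmethyleneiminium iodide (Eschenmoser's salt), C=[N+](C)C.[I-]
Why: Mannich aminomethylation of the nucleophilic pyrone C3, loss of dimethylamine to the methylidene pyrandione (an ortho-quinone-methide-type acceptor) and Friedel–Crafts-type conjugate addition of C6, the only free ring carbon of 11, form the methylene bridge; forming 16 before 11 is added suppresses the pyrone–pyrone dimer, and the mild base-free conditions leave the stereocentre and the chromene untouched.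

**Compound list**
1 | tiglic acid, (E)-2-methylbut-2-enoic acid | C/C=C(\C)C(=O)O | starting material
2 | triethylsilyl (E)-2-methylbut-2-enoate | C/C=C(\C)C(=O)O[Si](CC)(CC)CC | intermediate (not isolated)
3 | 1,1-bis(triethylsilyloxy)-2-methylbut-1-ene | CCC(C)=C(O[Si](CC)(CC)CC)O[Si](CC)(CC)CC | intermediate
4 | triethylsilyl (S)-2-methylbutanoate | CC[C@H](C)C(=O)O[Si](CC)(CC)CC | intermediate (not isolated)
5 | (S)-2-methylbutanoic acid | CC[C@H](C)C(=O)O | intermediate
6 | phloroglucinol, benzene-1,3,5-triol | Oc1cc(O)cc(O)c1 | starting material
7 | (S)-2-methylbutanoyl chloride | CC[C@H](C)C(=O)Cl | intermediate (not isolated)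
8 | (2S)-2-methyl-1-(2,4,6-trihydroxyphenyl)butan-1-one | CC[C@H](C)C(=O)c1c(O)cc(O)cc1O | intermediate
9 | 3-methylbut-2-enal | CC(C)=CC=O | starting material
10 | 3,5-dihydroxy-2-[(2S)-2-methylbutanoyl]-6-(3-methylbut-2-en-1-ylidene)cyclohexa-2,4-dien-1-one | CC[C@H](C)C(=O)C1=C(O)C=C(O)C(=CC=C(C)C)C1=O | intermediate (not isolated)
11 | (2S)-1-(5,7-dihydroxy-2,2-dimethyl-2H-chromen-8-yl)-2-methylbutan-1-one | CC[C@H](C)C(=O)c1c(O)cc(O)c2C=CC(C)(C)Oc12 | intermediate
12 | pentan-3-one | CCC(=O)CC | starting material
13 | malonyl dichloride | O=C(Cl)CC(=O)Cl | starting material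
14 | 3-(trimethylsilyloxy)pent-2-ene (E/Z mixture) | CC=C(CC)O[Si](C)(C)C | intermediate (not isolated)
15 | 6-ethyl-4-hydroxy-5-methyl-2H-pyran-2-one | CCc1oc(=O)cc(O)c1C | intermediate
16 | 3-[(dimethylamino)methyl]-6-ethyl-4-hydroxy-5-methyl-2H-pyran-2-one (formed as its hydroiodide) | CCc1oc(=O)c(CN(C)C)c(O)c1C | intermediate (not isolated)
17 | 6-ethyl-5-methyl-3-methylidene-2H-pyran-2,4(3H)-dione | CCC1=C(C)C(=O)C(=C)C(=O)O1 | intermediate (not isolated)
18 | 3-({5,7-dihydroxy-2,2-dimethyl-8-[(2S)-2-methylbutanoyl]-2H-chromen-6-yl}methyl)-6-ethyl-4-hydroxy-5-methyl-2H-pyran-2-one | CCc1oc(=O)c(Cc2c(O)c3c(c(C(=O)[C@@H](C)CC)c2O)OC(C)(C)C=C3)c(O)c1C | target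

**Step count:** 6 steps in total; longest linear sequence 5 steps (steps 1, 2, 3, 4, 6).

**Three steps most likely to fail**

Step 2 (the new protonation). The risk is a modest ee, because the two faces differ only by methyl versus ethyl, or racemic background methanolysis. The fallback uses known chemistry and sets out from tiglic acid 1. It is hydrogenated with Ru(OAc)2[(S)-H8-BINAP] (H2, MeOH, rt), the established asymmetric hydrogenation of this acid, to give (S)-2-methylbutanoic acid 5 directly. The catalyst antipode is checked by the sign of rotation. The route is rejoined at 5, step 1 falls away, and no compound outside the list is made (F0).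

Step 3 (Friedel–Crafts acylation). The risk is partial racemisation of the acyl unit through acylium/ketene equilibration under AlCl3, or over-acylation. Ketone 8 is crystalline, so ee can be checked and raised there. The fallback sets out from acid 5. Commercial 1,3,5-tris(benzyloxy)benzene is acylated with the mixed anhydride formed from 5 and trifluoroacetic anhydride (CH2Cl2, 0 °C to rt, no Lewis acid) to give (2S)-2-methyl-1-[2,4,6-tris(benzyloxy)phenyl]butan-1-one F1. Hydrogenolysis of the three benzyl ethers (H2, Pd/C, EtOAc, rt) returns to the route at ketone 8.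

Step 4 (chromene formation). The risk is regiochemistry: ring closure onto the para oxygen gives the 6-acyl isomer, possibly as the major product, and a second chromenylation can also occur. The fallback sets out from ketone 8. The para hydroxyl, the only one not flanked by the acyl group, is silylated selectively (iPr3SiCl, imidazole, DMF, 0 °C) to give (2S)-1-[2,6-dihydroxy-4-(triisopropylsilyloxy)phenyl]-2-methylbutan-1-one F2. Condensation with 9 under the step 4 conditions can then close only onto an ortho oxygen and gives (2S)-1-[7-hydroxy-2,2-dimethyl-5-(triisopropylsilyloxy)-2H-chromen-8-yl]-2-methylbutan-1-one F3. Desilylation (Bu4NF, AcOH, THF, 0 °C) returns to the route at chromene 11.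

**Further compounds**
F0 | step 2 | none | none
F1 | step 3 | (2S)-2-methyl-1-[2,4,6-tris(benzyloxy)phenyl]butan-1-one | CC[C@H](C)C(=O)c1c(OCc2ccccc2)cc(OCc2ccccc2)cc1OCc1ccccc1
F2 | step 4 | (2S)-1-[2,6-dihydroxy-4-(triisopropylsilyloxy)phenyl]-2-methylbutan-1-one | CC[C@H](C)C(=O)c1c(O)cc(O[Si](C(C)C)(C(C)C)C(C)C)cc1O
F3 | step 4 | (2S)-1-[7-hydroxy-2,2-dimethyl-5-(triisopropylsilyloxy)-2H-chromen-8-yl]-2-methylbutan-1-one | CC[C@H](C)C(=O)c1c(O)cc(O[Si](C(C)C)(C(C)C)C(C)C)c2C=CC(C)(C)Oc12
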